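The disconnection cuts the two σ-bonds that flank the cyclobutane–cyclopentane fusion, C16–C17 and C18–C19 (carbons numbered along the SMILES, C1 = side-chain CH3, C24 = ester carbon). Both form in one decarboxylative radical cascade: a C16 radical on the preformed ester-bearing cyclohexene closes the second cyclohexene onto the strained, facially biased cyclobutene C17=C18 (6-exo), and the cyclobutyl radical C18 closes the cyclopentane (5-exo) onto a C19 tosylhydrazone, a traceless acceptor that ends as the unsubstituted CH2. The precursor is a (Z)-alkene-linked trans-3,4-disubstituted cyclobutene–cyclohexene carrying an N-acyloxyphthalimide at C16 and the aldehyde hydrazone on C20; its halves come from 2-pyrone photoisomer alkylation and a quinone-ketal Diels–Alder adduct.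

Key step: step 16

Remark (numbering): C1–C10 side chain from the terminal CH3; C11/C12/C17/C18 cyclobutane; C13=C14 and C21=C22 ring alkenes; C15/C16/C20/C23 ring CH; C19 ring CH2; C24 ester carbon.
Assumption: (5S)-5-(d-menthyloxy)furan-2(5H)-one (13) is purchased. The carbinol configuration drawn in 16, 17 and 19 and the N-bearing carbon in 23 are lost later and are of no consequence.

Step 1
Reactants: 1 dec-9-yn-1-ol
Product: 2 dec-8-yn-1-ol
Conditions: KOtBu, DMSO, rt; aq. NH4Cl
Reagents that add atoms: none
Why: Base-mediated propargyl–allenyl isomerisation should move the terminal alkyne one position inward to the more stable methyl-capped internal alkyne.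

Step 2
Reactants: 2 dec-8-yn-1-ol
Product: 3 (E)-dec-8-en-1-ol
Conditions: Li, NH3(l)/THF, t-BuOH, −33 °C; NH4Cl
Reagents that add atoms: none
Why: Dissolving-metal (Birch-type) reduction of an isolated internal alkyne should give the E-alkene through the trans vinyl radical anion.

Step 3
Reactants: 3 (E)-dec-8-en-1-ol
Product: 4 (E)-10-iododec-2-ene
Conditions: I2, PPh3, imidazole, CH2Cl2, 0 °C → rt
Reagents that add atoms: iodine, II
Why: Appel iodination of a primary alcohol; the remote alkene is untouched.

Step 4
Reactants: 5 2H-pyran-2-one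
Product: 6 (±)-2-oxabicyclo[2.2.0]hex-5-en-3-one
Conditions: hν (300 nm), Et2O, −10 °C
Reagents that add atoms: none
Why: Photochemical disrotatory 4π electrocyclisation of 2-pyrone should give its strained bicyclic valence isomer, a cyclobutene with an allylic carboxylate leaving group.

Step 5
Reactants: 4 (E)-10-iododec-2-ene; 6 (±)-2-oxabicyclo[2.2.0]hex-5-en-3-one
Product: 8 (1S,4S)-4-[(E)-dec-8-enyl]cyclobut-2-ene-1-carboxylic acid, via (E)-dec-8-enylzinc iodide 7 (not isolated)
Conditions: Zn dust, LiCl, THF, 40 °C; then 6, Pd2(dba)3 (2.5 mol%), BINOL-derived bis(1-phenylethyl)amine phosphoramidite (6 mol%, enantiomer giving the 1S,4S acid), THF, −20 °C → rt; 1 M HCl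
Reagents that add atoms: none
Why: After zinc insertion, Pd-catalysed asymmetric allylic alkylation should convert both enantiomers of 6 into one meso η3-cyclobutenyl-palladium carboxylate; transmetalation and reductive elimination then place the alkyl group anti to the carboxylate (trans) at the allyl terminus chosen by the ligand, setting C11 and C12 stereoconvergently.

Step 6
Reactants: 8 (1S,4S)-4-[(E)-dec-8-enyl]cyclobut-2-ene-1-carboxylic acid
Product: 9 [(1S,4S)-4-[(E)-dec-8-enyl]cyclobut-2-en-1-yl]methanol
Conditions: LiAlH4, Et2O, 0 °C; aq. NaOH work-up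
Reagents that add atoms: none
Why: Hydride reduction of the acid to the primary alcohol; this also removes the carboxyl group that lowers the barrier to cyclobutene ring opening.

Step 7
Reactants: 9 [(1S,4S)-4-[(E)-dec-8-enyl]cyclobut-2-en-1-yl]methanol
Product: 10 (3S,4S)-3-[(E)-dec-8-enyl]-4-(iodomethyl)cyclobut-1-ene
Conditions: I2, PPh3, imidazole, CH2Cl2, 0 °C
Reagents that add atoms: iodine, II
Why: Appel iodination at the primary carbon; no stereocentre is involved.

Step 8
Reactants: 10 (3S,4S)-3-[(E)-dec-8-enyl]-4-(iodomethyl)cyclobut-1-ene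
Product: 11 {[(1S,4S)-4-[(E)-dec-8-enyl]cyclobut-2-en-1-yl]methyl}triphenylphosphonium iodide
Conditions: PPh3, MeCN, 70 °C
Reagents that add atoms: triphenylphosphine, c1ccc(cc1)P(c1ccccc1)c1ccccc1
Why: SN2 quaternisation of the primary iodide, well below the temperature at which a 3,4-dialkylcyclobutene opens.

Step 9
Reactants: 12 2-methoxyphenol; 13 (5S)-5-(d-menthyloxy)furan-2(5H)-one
Product: 15 endo Diels–Alder adduct (3,3-dimethoxybicyclo[2.2.2]oct-5-en-2-one cis-fused to the menthyloxy-γ-butyrolactone), via masked o-benzoquinone 14 (not isolated)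
Conditions: PhI(OAc)2 (1.2 equiv), 13 (3 equiv, excess recovered), MeOH, 50 °C, 12 added over 8 h
Reagents that add atoms: methanol, CO
Why: Oxidative dearomatisation gives dienone 14, which is trapped in a Diels–Alder reaction in which the lactone C=O carbon ends next to the ketone-side bridgehead (ortho rule of these dienones), the lactone lies under the new alkene (endo) and the diene adds anti to the menthyloxy group, so C15, C20 and C23 (and the temporary C16 centre) are set in absolute terms.

Step 10
Reactants: 15 endo Diels–Alder adduct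
Product: 16 hydroxy ketal (bridge ketone reduced to the secondary alcohol)
Conditions: NaBH4, MeOH, 0 °C
Reagents that add atoms: none
Why: Borohydride should reduce only the strained bridge ketone, turning the keto-ketal into the latent α-ketol that later differentiates C19 (aldehyde) from C24 (ester).

Step 11
Reactants: 16 hydroxy ketal
Product: 17 α-ketol γ-hydroxylactone (bridge ketone free; masked C14 aldehyde and C16 acid)
Conditions: TFA/H2O (4:1), 40 °C
Reagents that add atoms: water, O
Why: Acid hydrolysis of the dimethyl ketal and of the menthyl acetal; the stereocentres that persist are bridgeheads or ring-fusion carbons and cannot epimerise.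

Step 12
Reactants: 17 α-ketol γ-hydroxylactone; 11 {[(1S,4S)-4-[(E)-dec-8-enyl]cyclobut-2-en-1-yl]methyl}triphenylphosphonium iodide
Product: 19 (Z)-alkene-linked cyclobutene bicyclic ketol acid, via phosphorus ylide 18 (not isolated)
Conditions: 11, NaHMDS, THF, −78 °C; then 17 (as sodium carboxylate, 1 equiv NaHMDS), −78 → 0 °C; pH 5 buffer
Reagents that add atoms: none
Why: Wittig olefination of the ring-opened hydroxylactone (aldehyde carboxylate) with a non-stabilised salt-free ylide should give the (Z)-alkene under kinetic control; the ketol sits as its alkoxide and the future ester stereocentre is still a non-enolisable bridgehead.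

Step 13
Reactants: 19 (Z)-alkene-linked cyclobutene bicyclic ketol acid
Product: 20 aldehyde ester acid (monocyclic cyclohexene: C20–CHO and C23–CO2Me cis; C16–CO2H)
Conditions: Pb(OAc)4, MeOH/benzene (1:1), 0 °C, 15 min
Reagents that add atoms: methanol, CO
Why: Criegee-type cleavage of the α-ketol through its methanol hemiketal should give the C19 aldehyde and the C24 methyl ester, necessarily cis because both carbons were tied in one bridge.

Step 14
Reactants: 20 aldehyde ester acid
Product: 21 (E)-tosylhydrazone acid
Conditions: TsNHNH2, MeOH, 0 °C → rt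
Reagents that add atoms: p-toluenesulfonyl hydrazide, Cc1ccc(cc1)S(=O)(=O)NN
Why: Condensation installs the C=N radical acceptor and at once masks the epimerisable β,γ-unsaturated aldehyde.

Step 15
Reactants: 21 (E)-tosylhydrazone acid
Product: 22 N-acyloxyphthalimide (redox-active ester at the C16 carboxyl)
Conditions: N-hydroxyphthalimide, DIC, CH2Cl2, 0 °C → rt
Reagents that add atoms: N-hydroxyphthalimide, ON1C(=O)c2ccccc2C1=O
Why: Carbodiimide esterification under base-free conditions gives the radical precursor without touching the ester α-centre.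

Step 16
Reactants: 22 N-acyloxyphthalimide
Product: 25 CNP0133550.1 (target), via cyclised N-alkyl-N'-tosylhydrazide 23 (not isolated), via monoalkyl diazene 24 (not isolated)
Conditions: [Ru(bpy)3](PF6)2 (2 mol%), Hantzsch ester (1.5 equiv), i-Pr2NEt·HBF4, CH2Cl2 (5 mM), blue LEDs, rt; then NaOAc·3H2O, MeOH, 65 °C
Reagents that add atoms: none
Why: Single-electron reduction of the N-acyloxyphthalimide releases CO2 and the secondary C16 radical, which adds 6-exo-trig to C17 of the cyclobutene (closing the cyclohexene that contains C12–C17), and the cyclobutyl radical at C18 then adds 5-exo-trig to the carbon of the C19 sulfonylhydrazone (closing the cyclopentane); hydrogen transfer gives hydrazide 23, which on warming with acetate loses sulfinate and then N2 through diazene 24, leaving C19 as CH2. The closest known types are reductive decarboxylative radical cyclisations of N-acyloxyphthalimides, tandem radical cyclisations onto hydrazone C=N acceptors, and the sulfinate/N2 loss of N-alkyl-N'-sulfonylhydrazides used in reductive C–C coupling with sulfonylhydrazones. C16 is set by closure on the ring face that carries the C15 tether (cis fusion), which is also anti to the C20 substituent; C17 is set by attack on the cyclobutene face syn to the C12 tether and anti to the C11 side chain (cis-bicyclo[4.2.0]); C18 is set because the five-membered ring can only fuse cis to the cyclobutane. The step needs the 6-exo closure to outrun hydrogen transfer to C16, 7-endo attack and a 1,2-vinyl shift of the homoallylic radical; cyclobutene strain, the rigid (Z)-alkene tether, high dilution and a slow hydrogen donor are meant to secure this, and the (E)-hydrazone keeps its N–H away from the radical.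

Compound list
1 | dec-9-yn-1-ol | C#CCCCCCCCCO | starting material
2 | dec-8-yn-1-ol | CC#CCCCCCCCO | intermediate
3 | (E)-dec-8-en-1-ol | C/C=C/CCCCCCCO | intermediate
4 | (E)-10-iododec-2-ene | C/C=C/CCCCCCCI | intermediate
5 | 2H-pyran-2-one | O=C1C=CC=CO1 | starting material
6 | (±)-2-oxabicyclo[2.2.0]hex-5-en-3-one (cis-fused, racemic) | O=C1OC2C=CC12 | intermediate
7 | (E)-dec-8-enylzinc iodide | C/C=C/CCCCCCC[Zn]I | intermediate (not isolated)
8 | (1S,4S)-4-[(E)-dec-8-enyl]cyclobut-2-ene-1-carboxylic acid (trans) | C/C=C/CCCCCCC[C@@H]1[C@@H](C(=O)O)C=C1 | intermediate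
9 | [(1S,4S)-4-[(E)-dec-8-enyl]cyclobut-2-en-1-yl]methanol | C/C=C/CCCCCCC[C@@H]1[C@@H](CO)C=C1 | intermediate
10 | (3S,4S)-3-[(E)-dec-8-enyl]-4-(iodomethyl)cyclobut-1-ene | C/C=C/CCCCCCC[C@@H]1[C@@H](CI)C=C1 | intermediate
11 | {[(1S,4S)-4-[(E)-dec-8-enyl]cyclobut-2-en-1-yl]methyl}triphenylphosphonium iodide | C/C=C/CCCCCCC[C@@H]1[C@@H](C[P+](c2ccccc2)(c2ccccc2)c2ccccc2)C=C1.[I-] | intermediate
12 | 2-methoxyphenol (guaiacol) | COc1ccccc1O | starting material
13 | (5S)-5-[(1S,2R,5S)-menthyloxy]furan-2(5H)-one | CC(C)[C@H]1CC[C@H](C)C[C@@H]1O[C@@H]1C=CC(=O)O1 | starting material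
14 | 6,6-dimethoxycyclohexa-2,4-dien-1-one (masked o-benzoquinone) | COC1(OC)C=CC=CC1=O | intermediate (not isolated)
15 | endo adduct: 3,3-dimethoxybicyclo[2.2.2]oct-5-en-2-one cis-fused to the 5-(d-menthyloxy)-γ-butyrolactone; lactone C=O on the carbon next to the ketone-side bridgehead, lactone anti to the keto-ketal bridge, O-menthyl anti to the bicycle | CC(C)[C@H]4CC[C@H](C)C[C@@H]4O[C@@H]2[C@@H]1[C@H](C(=O)O2)[C@@H]3C=C[C@H]1C(OC)(OC)C3=O | intermediate
16 | hydroxy ketal: as 15 with the bridge ketone reduced to CH–OH (expected major epimer drawn) | CC(C)[C@H]4CC[C@H](C)C[C@@H]4O[C@@H]2[C@@H]1[C@H](C(=O)O2)[C@@H]3C=C[C@H]1C(OC)(OC)[C@@H]3O | intermediate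
17 | α-ketol γ-hydroxylactone: bicyclo[2.2.2]octenone with bridge CH(OH)–C(=O), cis-fused 5-hydroxy-γ-butyrolactone (one anomer drawn, equilibrating) | O[C@@H]2[C@@H]1[C@H](C(=O)O2)[C@@H]3C=C[C@H]1C(=O)[C@@H]3O | intermediate
18 | phosphorus ylide from 11 | C/C=C/CCCCCCC[C@@H]1[C@@H](C=P(c2ccccc2)(c2ccccc2)c2ccccc2)C=C1 | intermediate (not isolated)
19 | bicyclic ketol acid carrying the (Z)-2-[(1R,4S)-configured trans-4-decenylcyclobutenyl]vinyl group on the carbon next to the ketone-side... ring carbon C15, CO2H on C16 (configuration as in SMILES) | C/C=C/CCCCCCC[C@@H]1[C@@H](/C=C\[C@@H]2[C@H](C(=O)O)[C@@H]3C=C[C@H]2C(=O)[C@@H]3O)C=C1 | intermediate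
20 | aldehyde ester acid: cyclohex-2-ene with 1-CO2Me (C23), 4-CHO (C20, cis to the ester), 5-CO2H (C16) and 6-[(Z)-alkenylcyclobutene] (C15, trans to ester and formyl) | C/C=C/CCCCCCC[C@@H]1[C@@H](/C=C\[C@@H]2[C@H](C(=O)O)[C@@H](C=O)C=C[C@H]2C(=O)OC)C=C1 | intermediate
21 | (E)-tosylhydrazone of 20 | C/C=C/CCCCCCC[C@@H]1[C@@H](/C=C\[C@@H]2[C@H](C(=O)O)[C@@H](/C=N/NS(=O)(=O)c3ccc(C)cc3)C=C[C@H]2C(=O)OC)C=C1 | intermediate
22 | N-acyloxyphthalimide of 21 (at the C16 carboxyl) | C/C=C/CCCCCCC[C@@H]1[C@@H](/C=C\[C@@H]2[C@H](C(=O)ON4C(=O)c5ccccc5C4=O)[C@@H](/C=N/NS(=O)(=O)c3ccc(C)cc3)C=C[C@H]2C(=O)OC)C=C1 | intermediate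
23 | cyclised tetracycle with NH–NHTs on C19 (mixture of C19 epimers) | C/C=C/CCCCCCC[C@@H]1[C@H]2C=C[C@@H]3[C@@H]4[C@H]2[C@H]1C(NNS(=O)(=O)c5ccc(C)cc5)[C@H]4C=C[C@H]3C(=O)OC | intermediate (not isolated)
24 | tetracycle with N=NH on C19 (monoalkyl diazene) | C/C=C/CCCCCCC[C@@H]1[C@H]2C=C[C@@H]3[C@@H]4[C@H]2[C@H]1C(N=N)[C@H]4C=C[C@H]3C(=O)OC | intermediate (not isolated)
25 | CNP0133550.1 | C/C=C/CCCCCCC[C@@H]1[C@H]2C=C[C@@H]3[C@@H]4[C@H]2[C@H]1C[C@H]4C=C[C@H]3C(=O)OC | target

Total step count: 16. Longest linear sequence: 12 steps (steps 1–3, 5–8, 12–16).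

Steps most likely to fail

Step 16. The C16 or C18 radical may be quenched by hydrogen transfer before ring closure, or sulfinate/N2 loss from 23 may be sluggish. Fallback: set out from 20. Condensation with 1-amino-2-phenylaziridine should give the N-aziridinylimine acid F1, and carbodiimide coupling with N-hydroxyphthalimide its redox-active ester F2. Under the same radical generation the adduct aminyl radical collapses irreversibly, with loss of styrene and N2, to the C19 radical inside the chain (the known tandem cyclisation of N-aziridinylimines). No N–H group is present and no separate fragmentation is needed; reduction of that radical comes back to the route at 25.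

Step 9. Self-dimerisation of 14 may outrun its cycloaddition with the only moderately reactive butenolide. Fallback: set out from 13 and 4-bromo-2-methoxyphenol F3. Its oxidation in methanol should give the 4-bromo masked o-benzoquinone F4, which does not dimerise and can be heated with 13 to the bromo adduct F5. Radical hydrodebromination of the vinyl bromide (Bu3SnH, AIBN) comes back to the route at 15.

Step 5. Discrimination between the two allyl termini may be poor with the functionalised alkylzinc halide, giving low enantiomeric purity. Fallback: set out from 6 and 7. The same coupling with an achiral palladium catalyst should give the racemic trans acid F6, which is resolved by crystallisation of the 1-phenylethylammonium salt F7, the amine enantiomer that precipitates the 1S,4S acid being chosen by trial; acidification comes back to the route at 8.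

Further compounds
F1 | step 16 | N-aziridinylimine acid (from 20 and 1-amino-2-phenylaziridine) | C/C=C/CCCCCCC[C@@H]1[C@@H](/C=C\[C@@H]2[C@H](C(=O)O)[C@@H](/C=N/N3CC3c4ccccc4)C=C[C@H]2C(=O)OC)C=C1
F2 | step 16 | N-acyloxyphthalimide of F1 | C/C=C/CCCCCCC[C@@H]1[C@@H](/C=C\[C@@H]2[C@H](C(=O)ON5C(=O)c6ccccc6C5=O)[C@@H](/C=N/N3CC3c4ccccc4)C=C[C@H]2C(=O)OC)C=C1
F3 | step 9 | 4-bromo-2-methoxyphenol | COc1cc(Br)ccc1O
F4 | step 9 | 4-bromo-6,6-dimethoxycyclohexa-2,4-dien-1-one | COC1(OC)C=C(Br)C=CC1=O
F5 | step 9 | bromo adduct (15 with Br on the alkene carbon next to the ketal-side bridgehead) | CC(C)[C@H]4CC[C@H](C)C[C@@H]4O[C@@H]2[C@@H]1[C@H](C(=O)O2)[C@@H]3C=C(Br)[C@H]1C(OC)(OC)C3=O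
F6 | step 5 | racemic trans-4-[(E)-dec-8-enyl]cyclobut-2-ene-1-carboxylic acid | C/C=C/CCCCCCC[C@@H]1[C@@H](C(=O)O)C=C1.C/C=C/CCCCCCC[C@H]1[C@H](C(=O)O)C=C1
F7 | step 5 | 1-phenylethylammonium salt of 8 (one amine enantiomer, its configuration not encoded in the SMILES) | C/C=C/CCCCCCC[C@@H]1[C@@H](C(=O)[O-])C=C1.CC([NH3+])c1ccccc1
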